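**Retrosynthetic overview**
1. Target 28 ⇐ enone 26: MeLi 1,2-addition makes the C4 carbinol, then acid unmasks the C1 ketone (dimethyl ketal) and the TES ether.
2. 26 ⇐ key fragment union: the tertiary α-keto radical from bromo enone 7 adds to the terminal olefin of side-chain diol 24 (forms C5–C1′, sets the quaternary centre anti to ethyl).
3. 7 ⇐ phenol: oxidative dearomatisation to the p-quinone monoketal, Cu-catalysed enantioselective Et2Zn addition with MeI trapping, α′-bromination.
4. 24 ⇐ Evans syn-aldol/LiBH4 ⇐ catalytic acetate aldol, TES, DIBAL ⇐ aldehyde 15 ⇐ two Cu-catalysed Grignard couplings of (S)-3-bromo-2-methylpropan-1-ol.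
5. Rings: the only ring is the phenol carbocycle, dearomatised in step 1 and carried through; no ring is formed later.

Assumption: the target is the single stereoisomer encoded by the SMILES, (4R,5R,6R) in the ring and (4R,7R,8S,10R,11R) in the side chain; chiral catalysts are specified by the product configuration they must deliver.

**Step 1**
Reactants: 1 phenol
Product: 3 4,4-dimethoxycyclohexa-2,5-dien-1-one, via 4-methoxyphenol 2 (not isolated)
Conditions: PhI(OAc)2 (2.1 equiv), MeOH, 0 °C → rt
Reagents that add atoms: methanol, CO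
Why: Hypervalent-iodine oxidative dearomatisation (Pelter oxidation): the first oxidation para-methoxylates phenol to 2 and the second traps methanol at the same carbon, giving the achiral p-quinone monoketal whose ketal carbon is the future C1 ketone and whose carbonyl carbon is the future C4 carbinol.

**Step 2**
Reactants: 3 4,4-dimethoxycyclohexa-2,5-dien-1-one
Product: 5 (5R,6R)-5-ethyl-4,4-dimethoxy-6-methylcyclohex-2-en-1-one, via ethylzinc enolate 4 (not isolated)
Conditions: Et2Zn (1.5 equiv), Cu(OTf)2 (2 mol %), Feringa BINOL phosphoramidite (4 mol %, the enantiomer giving 5R), toluene, −25 °C; then MeI, HMPA, 0 °C → rt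
Reagents that add atoms: diethylzinc, CC[Zn]CC; iodomethane, CI
Why: Feringa Cu–phosphoramidite asymmetric conjugate addition desymmetrises the prochiral dienone and sets the ethyl-bearing centre (future C6 of the target, R), and the zinc enolate is methylated anti to ethyl (tandem conjugate addition–enolate alkylation) at a centre that is re-made in step 14.

**Step 3**
Reactants: 5 (5R,6R)-5-ethyl-4,4-dimethoxy-6-methylcyclohex-2-en-1-one
Product: 7 (5S,6R)-6-bromo-5-ethyl-4,4-dimethoxy-6-methylcyclohex-2-en-1-one, via lithium dienolate 6 (not isolated)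
Conditions: LiHMDS, THF, −78 °C; then NBS, −78 °C
Reagents that add atoms: N-bromosuccinimide, O=C1CCC(=O)N1Br
Why: C6 is the only enolisable position, so kinetic enolisation and electrophilic bromination of the cross-conjugated dienolate give the tertiary α-bromo enone (bromine anti to ethyl; its configuration is irrelevant because C6 becomes a planar radical).

**Step 4**
Reactants: 8 (2S)-3-bromo-2-methylpropan-1-ol
Product: 10 (2R)-2-methylpent-4-en-1-ol, via bromomagnesium alkoxide 9 (not isolated)
Conditions: CH2=CHMgBr (2.5 equiv), Li2CuCl4 (3 mol %), THF/NMP, −20 °C → rt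
Reagents that add atoms: vinylmagnesium bromide, C=C[Mg]Br
Why: Kochi–Cahiez copper-catalysed Grignard cross-coupling of the primary bromide (as its magnesium alkoxide) with vinylmagnesium bromide; the methyl stereocentre is not touched (S→R is only a CIP change).

**Step 5**
Reactants: 10 (2R)-2-methylpent-4-en-1-ol
Product: 11 (4R)-5-iodo-4-methylpent-1-ene
Conditions: I2, PPh3, imidazole, CH2Cl2, 0 °C
Reagents that add atoms: iodine, II
Why: Garegg–Samuelsson (Appel-type) iodination of the primary alcohol with no reaction at the stereocentre.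

**Step 6**
Reactants: 11 (4R)-5-iodo-4-methylpent-1-ene; 8 (2S)-3-bromo-2-methylpropan-1-ol
Product: 14 (2R,5S)-2,5-dimethyloct-7-en-1-ol, via Grignard reagent 12 (not isolated), via chloromagnesium alkoxide 13 (not isolated)
Conditions: 11, Mg, THF; 8, MeMgCl (1 equiv), THF, −20 °C; combine, Li2CuCl4 (3 mol %), NMP, 0 °C → rt
Reagents that add atoms: none
Why: Copper-catalysed sp3–sp3 Grignard coupling (Kochi–Cahiez) of 12 with the bromide, masked beforehand as its chloromagnesium alkoxide 13 by sacrificial MeMgCl so that none of 12 is spent on the hydroxyl, joins the two methyl-bearing units into the 1,4-dimethyl array, both stereocentres coming unchanged from 8.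

**Step 7**
Reactants: 14 (2R,5S)-2,5-dimethyloct-7-en-1-ol
Product: 15 (2R,5S)-2,5-dimethyloct-7-enal
Conditions: TEMPO (10 mol %), PhI(OAc)2, CH2Cl2, rt
Reagents that add atoms: none
Why: TEMPO/PhI(OAc)2 oxidation stops at the aldehyde under non-basic conditions, so the α-methyl centre does not epimerise and the olefin is untouched.

**Step 8**
Reactants: 15 (2R,5S)-2,5-dimethyloct-7-enal
Product: 17 methyl (3S,4R,7S)-3-hydroxy-4,7-dimethyldec-9-enoate, via trimethylsilyl ether 16 (not isolated)
Conditions: CH2=C(OMe)OTMS, Carreira Ti(IV)–binaphthyl Schiff-base catalyst (5 mol %, antipode giving 3S), Et2O, −10 °C; then 1 M HCl, THF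
Reagents that add atoms: 1-methoxy-1-(trimethylsilyloxy)ethene, C=C(OC)O[Si](C)(C)C
Why: Carreira catalytic enantioselective Mukaiyama acetate aldol, in which the catalyst overrides the weak Felkin bias of the α-methyl aldehyde and sets C3 as S (anti to the C4 methyl), followed by acidic desilylation.

**Step 9**
Reactants: 17 methyl (3S,4R,7S)-3-hydroxy-4,7-dimethyldec-9-enoate
Product: 18 methyl (3S,4R,7S)-4,7-dimethyl-3-(triethylsilyloxy)dec-9-enoate
Conditions: TESCl, imidazole, DMF, 0 °C
Reagents that add atoms: chlorotriethylsilane, CC[Si](Cl)(CC)CC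
Why: Standard silylation; the TES ether survives the following steps and is removed by the acid of step 15.

**Step 10**
Reactants: 18 methyl (3S,4R,7S)-4,7-dimethyl-3-(triethylsilyloxy)dec-9-enoate
Product: 19 (3S,4R,7S)-4,7-dimethyl-3-(triethylsilyloxy)dec-9-enal
Conditions: DIBAL-H (1.1 equiv), CH2Cl2, −78 °C; Rochelle salt
Reagents that add atoms: none
Why: DIBAL-H half-reduction of the β-silyloxy methyl ester via the aluminium hemiacetal that is stable at −78 °C, giving the aldehyde without epimerisation.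

**Step 11**
Reactants: 20 butanoyl chloride
Product: 21 (4S)-4-benzyl-3-butanoyl-1,3-oxazolidin-2-one
Conditions: (S)-4-benzyloxazolidin-2-one, n-BuLi, THF, −78 °C; then 20
Reagents that add atoms: (4S)-4-benzyl-1,3-oxazolidin-2-one, O=C1N[C@@H](Cc2ccccc2)CO1
Why: N-acylation of the lithiated Evans oxazolidinone with butanoyl chloride installs the auxiliary for the syn-aldol.

**Step 12**
Reactants: 21 (4S)-4-benzyl-3-butanoyl-1,3-oxazolidin-2-one; 19 (3S,4R,7S)-4,7-dimethyl-3-(triethylsilyloxy)dec-9-enal
Product: 23 (4S)-4-benzyl-3-[(2S,3R,5S,6R,9S)-2-ethyl-3-hydroxy-6,9-dimethyl-5-(triethylsilyloxy)dodec-11-enoyl]-1,3-oxazolidin-2-one, via dibutylboron enolate 22 (not isolated)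
Conditions: Bu2BOTf, Et3N, CH2Cl2, −78 → 0 °C; then 19, −78 → 0 °C; pH 7 buffer, MeOH, H2O2
Reagents that add atoms: none
Why: Evans boron syn-aldol: the (Z)-dibutylboron enolate reacts through a Zimmerman–Traxler chair under auxiliary control (>20:1), setting C2 (S) and C3 (R) independently of the β-silyloxy centre.

**Step 13**
Reactants: 23 the Evans aldol adduct
Product: 24 (2R,3R,5S,6R,9S)-2-ethyl-6,9-dimethyl-5-(triethylsilyloxy)dodec-11-ene-1,3-diol
Conditions: LiBH4, MeOH (1 equiv), Et2O, 0 °C
Reagents that add atoms: none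
Why: LiBH4 reductive cleavage of the imide gives the primary alcohol (the hydroxymethyl group) and returns the auxiliary; no stereocentre is touched and any silyl migration within the triol array is harmless because all three oxygens end up free.

**Step 14**
Reactants: 24 (2R,3R,5S,6R,9S)-2-ethyl-6,9-dimethyl-5-(triethylsilyloxy)dodec-11-ene-1,3-diol; 7 (5S,6R)-6-bromo-5-ethyl-4,4-dimethoxy-6-methylcyclohex-2-en-1-one
Product: 26 (5R,6R)-5-ethyl-6-[(4R,7R,8S,10R,11R)-10-hydroxy-11-(hydroxymethyl)-4,7-dimethyl-8-(triethylsilyloxy)tridecyl]-4,4-dimethoxy-6-methylcyclohex-2-en-1-one, via secondary bromide adduct 25 (not isolated)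
Conditions: 7 (1.5 equiv), fac-Ir(ppy)3 (1 mol %), MeCN, blue LEDs, rt; then (Me3Si)3SiH, AIBN, toluene, 80 °C
Reagents that add atoms: none
Why: Key step, a photoredox atom-transfer radical addition (Kharasch type): the electrophilic tertiary α-keto radical from 7 adds to the terminal carbon of the unactivated olefin of 24 on the face anti to the pseudo-axial C5 ethyl group (A1,2 strain with the C6 methyl), which creates the quaternary centre (6R) and joins the fragments, while bromine transfer from 7 carries the chain and the secondary bromide 25 is then reduced by (Me3Si)3SiH in the same flask.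

**Step 15**
Reactants: 26 the coupled enone
Product: 28 (4R,5R,6R)-5-[(4R,7R,8S,10R,11R)-8,10-dihydroxy-11-(hydroxymethyl)-4,7-dimethyltridecyl]-6-ethyl-4-hydroxy-4,5-dimethylcyclohex-2-en-1-one, via tertiary carbinol ketal 27 (not isolated)
Conditions: MeLi (5 equiv), THF, −78 °C; then 1 M aq HCl, THF, 0 °C → rt
Reagents that add atoms: methyllithium, C[Li]; water, O
Why: MeLi adds 1,2 to the non-enolisable enone from the face opposite the C6 methyl and C5 ethyl groups (axial attack anti to the axial α-methyl) to give the (R)-carbinol, and aqueous HCl then hydrolyses the allylic dimethyl ketal to the enone (standard p-quinol-ketal unmasking) and cleaves the TES ether.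

**Compound list**
1 | phenol | Oc1ccccc1 | starting material
2 | 4-methoxyphenol | COc1ccc(O)cc1 | intermediate (not isolated)
3 | 4,4-dimethoxycyclohexa-2,5-dien-1-one | COC1(OC)C=CC(=O)C=C1 | intermediate
4 | ethylzinc enolate, ethyl{[(3R)-3-ethyl-4,4-dimethoxycyclohexa-1,5-dien-1-yl]oxy}zinc | CC[Zn]OC1=C[C@@H](CC)C(OC)(OC)C=C1 | intermediate (not isolated)
5 | (5R,6R)-5-ethyl-4,4-dimethoxy-6-methylcyclohex-2-en-1-one | C[C@@H]1[C@@H](CC)C(OC)(OC)C=CC1=O | intermediate
6 | lithium (3R)-3-ethyl-4,4-dimethoxy-2-methylcyclohexa-1,5-dien-1-olate | [Li]OC1=C(C)[C@@H](CC)C(OC)(OC)C=C1 | intermediate (not isolated)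
7 | (5S,6R)-6-bromo-5-ethyl-4,4-dimethoxy-6-methylcyclohex-2-en-1-one | C[C@@]1(Br)[C@@H](CC)C(OC)(OC)C=CC1=O | intermediate
8 | (2S)-3-bromo-2-methylpropan-1-ol | OC[C@H](C)CBr | starting material
9 | bromomagnesium (2S)-3-bromo-2-methylpropan-1-olate | Br[Mg]OC[C@H](C)CBr | intermediate (not isolated)
10 | (2R)-2-methylpent-4-en-1-ol | OC[C@H](C)CC=C | intermediate
11 | (4R)-5-iodo-4-methylpent-1-ene | IC[C@H](C)CC=C | intermediate
12 | [(2R)-2-methylpent-4-en-1-yl]magnesium iodide | I[Mg]C[C@H](C)CC=C | intermediate (not isolated)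
13 | chloromagnesium (2S)-3-bromo-2-methylpropan-1-olate | Cl[Mg]OC[C@H](C)CBr | intermediate (not isolated)
14 | (2R,5S)-2,5-dimethyloct-7-en-1-ol | OC[C@H](C)CC[C@H](C)CC=C | intermediate
15 | (2R,5S)-2,5-dimethyloct-7-enal | O=C[C@H](C)CC[C@H](C)CC=C | intermediate
16 | methyl (3S,4R,7S)-4,7-dimethyl-3-(trimethylsilyloxy)dec-9-enoate | COC(=O)C[C@H](O[Si](C)(C)C)[C@H](C)CC[C@H](C)CC=C | intermediate (not isolated)
17 | methyl (3S,4R,7S)-3-hydroxy-4,7-dimethyldec-9-enoate | COC(=O)C[C@H](O)[C@H](C)CC[C@H](C)CC=C | intermediate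
18 | methyl (3S,4R,7S)-4,7-dimethyl-3-(triethylsilyloxy)dec-9-enoate | COC(=O)C[C@H](O[Si](CC)(CC)CC)[C@H](C)CC[C@H](C)CC=C | intermediate
19 | (3S,4R,7S)-4,7-dimethyl-3-(triethylsilyloxy)dec-9-enal | O=CC[C@H](O[Si](CC)(CC)CC)[C@H](C)CC[C@H](C)CC=C | intermediate
20 | butanoyl chloride | CCCC(Cl)=O | starting material
21 | (4S)-4-benzyl-3-butanoyl-1,3-oxazolidin-2-one | CCCC(=O)N1[C@@H](Cc2ccccc2)COC1=O | intermediate
22 | (Z)-dibutylboron enolate of 21 | CC/C=C(\OB(CCCC)CCCC)N1[C@@H](Cc2ccccc2)COC1=O | intermediate (not isolated)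
23 | (4S)-4-benzyl-3-[(2S,3R,5S,6R,9S)-2-ethyl-3-hydroxy-6,9-dimethyl-5-(triethylsilyloxy)dodec-11-enoyl]-1,3-oxazolidin-2-one | CC[C@H](C(=O)N1[C@@H](Cc2ccccc2)COC1=O)[C@H](O)C[C@H](O[Si](CC)(CC)CC)[C@H](C)CC[C@H](C)CC=C | intermediate
24 | (2R,3R,5S,6R,9S)-2-ethyl-6,9-dimethyl-5-(triethylsilyloxy)dodec-11-ene-1,3-diol | CC[C@H](CO)[C@H](O)C[C@H](O[Si](CC)(CC)CC)[C@H](C)CC[C@H](C)CC=C | intermediate
25 | (5R,6R)-6-[(4S,7R,8S,10R,11R)-2-bromo-10-hydroxy-11-(hydroxymethyl)-4,7-dimethyl-8-(triethylsilyloxy)tridecyl]-5-ethyl-4,4-dimethoxy-6-methylcyclohex-2-en-1-one (both C2′ epimers) | CC[C@H](CO)[C@H](O)C[C@H](O[Si](CC)(CC)CC)[C@H](C)CC[C@H](C)CC(Br)C[C@]1(C)[C@@H](CC)C(OC)(OC)C=CC1=O | intermediate (not isolated)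
26 | (5R,6R)-5-ethyl-6-[(4R,7R,8S,10R,11R)-10-hydroxy-11-(hydroxymethyl)-4,7-dimethyl-8-(triethylsilyloxy)tridecyl]-4,4-dimethoxy-6-methylcyclohex-2-en-1-one | CC[C@H](CO)[C@H](O)C[C@H](O[Si](CC)(CC)CC)[C@H](C)CC[C@H](C)CCC[C@]1(C)[C@@H](CC)C(OC)(OC)C=CC1=O | intermediate
27 | (1R,5R,6R)-5-ethyl-6-[(4R,7R,8S,10R,11R)-10-hydroxy-11-(hydroxymethyl)-4,7-dimethyl-8-(triethylsilyloxy)tridecyl]-4,4-dimethoxy-1,6-dimethylcyclohex-2-en-1-ol | CC[C@H](CO)[C@H](O)C[C@H](O[Si](CC)(CC)CC)[C@H](C)CC[C@H](C)CCC[C@]1(C)[C@@H](CC)C(OC)(OC)C=C[C@@]1(C)O | intermediate (not isolated)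
28 | (4R,5R,6R)-5-[(4R,7R,8S,10R,11R)-8,10-dihydroxy-11-(hydroxymethyl)-4,7-dimethyltridecyl]-6-ethyl-4-hydroxy-4,5-dimethylcyclohex-2-en-1-one | CC[C@H](CO)[C@H](O)C[C@H](O)[C@H](C)CC[C@H](C)CCC[C@]1(C)[C@@H](CC)C(=O)C=C[C@@]1(C)O | target

**Totals and risks**
Total step count: 15. Longest linear sequence: 11 steps (steps 4–10, then 12–15).

Most likely to fail, first: step 14. A tertiary α-keto radical adds only slowly to a monosubstituted, unactivated olefin, so 7 may be reduced or eliminate HBr first. The adduct radical can also cyclise onto the ring enone, and the facial selectivity rests on one neighbouring ethyl group. The fallback sets out from 5. Its lithium dienolate 6 is quenched with diethyl dixanthogen to give the tertiary xanthate S-[(1R,6S)-6-ethyl-5,5-dimethoxy-1-methyl-2-oxocyclohex-3-en-1-yl] O-ethyl carbonodithioate F1. Zard degenerative xanthate-transfer addition of F1 to 24 (dilauroyl peroxide, 1,2-dichloroethane, reflux), which tolerates slow additions to unactivated olefins, gives the secondary xanthate adduct F2. Reductive removal of the xanthate with (Me3Si)3SiH/AIBN comes back to the route at 26.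

Second: step 15. The carbonyl is flanked by a methyl and a CH2 chain on the quaternary carbon, so MeLi may prefer the wrong face, the one that carries the ring methyl and ethyl groups. The fallback turns such a preference to use and sets out from 26. Wittig methylenation (Ph3P=CH2, toluene, 80 °C) gives the exocyclic diene F3. Buffered mCPBA or DMDO then epoxidises the exocyclic olefin from that same face, so oxygen is placed where MeLi would have put carbon, giving the spiro-epoxide F4. LiEt3BH opens F4 at its CH2 terminus, which makes the new methyl group on the face of the side chain, and comes back to the route at 27, which is hydrolysed with aqueous HCl as in step 15.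

Third: step 8. The required C3 configuration is anti-Felkin, so catalyst and aldehyde are mismatched and the diastereomer ratio may erode. The fallback sets out from 15. Roskamp homologation (methyl diazoacetate, SnCl2, CH2Cl2) gives the β-keto ester methyl (4R,7S)-4,7-dimethyl-3-oxodec-9-enoate F5. Noyori asymmetric transfer hydrogenation (RuCl(p-cymene)(TsDPEN), hand chosen for 3S, HCO2H/Et3N) leaves the olefin alone and comes back to the route at 17.

**Further compounds**
F1 | step 14 | S-[(1R,6S)-6-ethyl-5,5-dimethoxy-1-methyl-2-oxocyclohex-3-en-1-yl] O-ethyl carbonodithioate | CCOC(=S)S[C@]1(C)[C@@H](CC)C(OC)(OC)C=CC1=O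
F2 | step 14 | xanthate adduct, 26 carrying an (ethoxycarbonothioyl)sulfanyl group at C2′ of the side chain (both C2′ epimers) | CC[C@H](CO)[C@H](O)C[C@H](O[Si](CC)(CC)CC)[C@H](C)CC[C@H](C)CC(SC(=S)OCC)C[C@]1(C)[C@@H](CC)C(OC)(OC)C=CC1=O
F3 | step 15 | exocyclic diene, 26 with the ring C=O replaced by C=CH2 | CC[C@H](CO)[C@H](O)C[C@H](O[Si](CC)(CC)CC)[C@H](C)CC[C@H](C)CCC[C@]1(C)[C@@H](CC)C(OC)(OC)C=CC1=C
F4 | step 15 | spiro-epoxide of F3 at the exocyclic olefin, oxygen on the face of the ring methyl and ethyl groups | CC[C@H](CO)[C@H](O)C[C@H](O[Si](CC)(CC)CC)[C@H](C)CC[C@H](C)CCC[C@]1(C)[C@@H](CC)C(OC)(OC)C=C[C@]13CO3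
F5 | step 8 | methyl (4R,7S)-4,7-dimethyl-3-oxodec-9-enoate | COC(=O)CC(=O)[C@H](C)CC[C@H](C)CC=C
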